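1. The pitfall in beta is to take free base for the limiting reagent, since its 0.320 M lies below the 0.40 M of electrophile. Neither earlier run tests this, because both charged more base than electrophile.

| setting | south-west | north-east | beta | delta | epsilon |
|---|---|---|---|---|---|
| electrophile | 0.40 M | 0.40 M | 0.40 M | 0.40 M | 0.40 M |
| nucleophile | 0.60 M | 0.60 M | 0.600 M | 0.600 M | 0.600 M |
| free base | 0.46 M | 2.1 M | 0.320 M | 0.640 M | 1.30 M |
| protic impurity | 0.020 M | 0.020 M | 0.0200 M | 0.0200 M | 0.0200 M |
| remark | run made earlier | run made earlier |  |  |  |
| time |  |  | 2.5 d | 2.5 d | 2.5 d |

| run | time / h | electrophile / % | target / % |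
|---|---|---|---|
| south-west | 2.50 | 81 | 4 |
| south-west | 4.00 | 73 | 8 |
| south-west | 6.00 | 65 | 12 |
| south-west | 10.0 | 47 | 18 |
| south-west | 20.0 | 26 | 21 |
| south-west | 30.0 | 16 | 25 |
| north-east | 5.00 | 68 | 10 |
| north-east | 10.0 | 51 | 15 |
| north-east | 15.0 | 37 | 19 |
| north-east | 20.0 | 29 | 25 |
| north-east | 25.0 | 17 | 24 |
| north-east | 30.0 | 14 | 23 |

(standard deviation of a reading: 2 percentage points)

- the analysis behind the earlier runs scatters by 2 percentage points, standard deviation
- what has gone from electrophile into another species counts as reacted, even if it can come back

* part of the electrophile that has reacted at the end, beta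
* part of the electrophile that has reacted at the end, delta
* part of the electrophile that has reacted at the end, epsilon
* what raising the concentration of free base from its lowest to its highest value here does to the part of the electrophile that has reacted (changes below 5 percentage points count as none) (no change / it falls / it rises)

2. I read the electrophile as falling by a steady factor per hour, the first-order law dc/dt = −k·c, with c for c(electrophile). Integrated from a reading at time s, it gives c(t) = c(s)·exp(−k·(t − s)).

3. I call k the decay constant, the apparent (pseudo-first-order) rate constant of electrophile loss: the logarithm of the ratio of the first to the last reading, divided by the time between them. The south-west run gives 0.0590 h⁻¹. The north-east run, with 4.57 times that base charge, gives about the same, 0.0632 h⁻¹. So, as far as these scattered readings show, base does not show in the constant between those two charges.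

4. Can beta's base last? The south-west run ends with 25 % target. If each target costs one base, and the rest of the lost electrophile costs none, which is my assumption, beta needs about 0.100 M by that time, less than its 0.320 M. The north-east target readings are 25 % at 20.0 h and 23 % at 30.0 h, so I assume that the need stays near that figure later on.

5. So I carry the south-west's last reading, 16 % at 30.0 h, on to 2.5 d. That leaves 2.73 %, so I expect 97.3 % reacted in beta, delta and epsilon alike, and no change with base.

6. The forecast says 77 % for beta, 97 % for delta, 97 % for epsilon, and it rises. Its ground for beta is “If base is consumed 1:1 (not proven, since both earlier runs had enough), reaction stalls near 75%.” On beta, and so on the trend, we part.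

7. The flasks give 96.0 % in beta, 96.0 % in delta and 96.0 % in epsilon; the trend is no change, a shift of 0.023 percentage points. At the end of beta, 62.3 % of the charged free base is still free. The decay constant 0.0590 h⁻¹ gave my estimate of 2.73 % of the electrophile there, and beta holds 4.0 %.

    electrophile + nucleophile → acid set free + target (k = 0.0401 M⁻¹ h⁻¹)
    nucleophile + acid set free ⇌ protonated nucleophile, settled at all times (K = 50.0 M⁻¹)
    acid set free + free base ⇌ salt of the base, settled at all times (K = 2300 M⁻¹)
    electrophile ⇌ dormant form (K = 19.2, k = 0.0439 h⁻¹)
    electrophile + protic impurity → quenched substrate (k = 10.3 M⁻¹ h⁻¹)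
    electrophile → decomposition product (k = 5.69 × 10⁻⁵ h⁻¹)

8. The neighbour flask is beta read at 25 h. Running 0.0590 h⁻¹ back from the south-west's last reading gives 78.5 % reacted; the computed result is 80.4 %.

The readings are simulated for substances that don't exist, noise included.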